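# Synthesis proposal for CNP0360342.1 (17)

Numbering used throughout: chain C1 (ester carbon) to C7 (the methyl on C6); ring C1'–C6', with C1' bonded to C6, C2'=C3', and C4' carrying OH and CH3.

## Analysis of the target

Target 17 is a C20 ester: a 4-hydroxy-4-methylcyclohex-2-enyl ring joined through C1' to C6 of a hept-2-enoate chain, with an acetoxy group at C4 and a 4-methylpent-3-enyl branch at C2. It has four stereocentres, C4' (R, tertiary allylic carbinol), C1' (S), C6 (R) and C4 (S), and an E-configured C2=C3 bond with the ester trans to C4. C4' and C1' are 1,4-related across the ring alkene, with the hydroxyl trans to the chain. C1' and C6 are a vicinal ring/chain pair in which C6 lies outside the ring. C4 is 1,3 to C6 and far from any ring control. The sensitive groups are the tertiary allylic alcohol (ionisation, dehydration), the γ-acetoxy enoate (an allylic acetate open to elimination and to ionisation by zerovalent palladium) and the acid-sensitive trisubstituted side-chain alkene. The difficulty is that nothing in the ring relays C4' to C1', and that C6 must be set next to C1' without a ring to hold it. The feature that invites the chosen move is the array C4'(OH)(CH3)–C3'H=C2'H–C1'H. This is the product pattern of a Wharton transposition of a 2,3-epoxy ketone, in which C2' is a carbonyl carbon and C1' its enolisable α'-carbon. The ring–chain bond C1'–C6 can therefore be made as an enolate C–C bond next to a temporary oxirane that already holds C4'.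

## Retrosynthetic reasoning

**17 to 16.** The C4–O acyl bond is cut last. An allylic acetate would not survive the hydride and palladium steps, and the secondary C4 hydroxyl can be acetylated in the presence of the hindered tertiary C4' hydroxyl.

**16 to 13 and 15 (from 14).** The bond from C2 to the first CH2 of the 4-methylpent-3-enyl branch is cut. The E geometry of 16 is what results when a carbon group replaces, with retention, a substituent that stood cis to C4 on C2. A cross-coupling of alkenyl iodide 13 with alkylzinc 15, made from bromide 14, achieves this and brings in six carbons at once.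

**13 to 11 (via 12).** H on C3 and I on C2 are removed to give an alkyne. The forward reaction is a trans-hydroalumination directed by the C4 alkoxide, which puts aluminium on C2 cis to C4 (aluminate 12), followed by iodinolysis. The alkene geometry is thus fixed by mechanism and not by a thermodynamic preference.

**11 to 8 and 9 (via 10).** The C3–C4 bond is cut. Addition of the zinc alkynylide 10 of methyl propiolate 9 to aldehyde 8 under a chiral catalyst forms C4 with reagent control, which is needed because C6 is too far away to direct it.

**8 to 7.** The aldehyde is traced to the ethyl ester, a change of oxidation level only.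

**7 to 5 (via 6).** The ring alkene and the tertiary alcohol are traced back by a retro-Wharton step to ketone 5, whose bicycle atoms map as C2 = C2', C1 = C3', C6 = C4' and C3 = C1'. This hides the acid-sensitive allylic alcohol as an oxirane and turns C1' into an α-carbon of a ketone. Because the C4'–O bond is never broken, the configuration at C4' passes unchanged into 7.

**5 to 2 and 3 (via 4).** This is the key disconnection: the C1'–C6 bond is cut, to be formed by Michael addition of the lithium enolate 4 of epoxy ketone 2 to ethyl crotonate 3. One step forms the ring–chain bond and sets C1' (relative to the oxirane) and C6 (relative to C1'). It also delivers C5 and C4 at the right oxidation level. Cutting here, and not at C5–C6 or C4–C5, leaves a seven-carbon ring piece and a four-carbon commodity ester.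

**2 to 1.** The oxirane is traced to 3-methylcyclohex-2-en-1-one 1 by catalytic asymmetric nucleophilic epoxidation. This single step fixes the absolute configuration from which C1' and C6 are then derived.

## Alternatives that were turned down

**Alternative 1:** the textbook route keeps the ring from the chiral pool as the dienol A1 and builds the chain on its isopropenyl group. The forward key step is hydroboration–oxidation of A1 to the primary alcohol A2, followed by oxidation, one-carbon extension to aldehyde 8 and the same end game. It was turned down because C6 would be created by addition to a 1,1-disubstituted alkene outside the ring. The only control element is C1', whose two ring neighbours (CH= and CH2) differ little in size, so low facial selectivity is expected. The ring alkene competes for the borane, and A2 is still one carbon short, so the step count is no lower and the hardest centre is left to chance.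

**Alternative 2:** cut C1'–C6 and form it by anti-SN2' opening of the vinyl oxirane A3 with an alkenylcopper reagent to give A4. This sets the trans 1,4-relation of hydroxyl and chain, the ring alkene and the tertiary alcohol in one step. It was turned down for three reasons:
- C6 arrives as an sp2 carbon (or, with a secondary alkylcopper, as a configurationally labile centre), so it must be set later by reduction of a trisubstituted alkene.
- Any hydroxyl-directed hydrogenation would attack the ring alkene next to the tertiary allylic hydroxyl first.
- A3 is volatile, acid-labile, and three steps from 1.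

**Alternative 3:** cut C1'–C6 and form it by an Ireland–Claisen rearrangement of the trans-diol monopropanoate A5 to the acid A6. Suprafacial transfer from the oxygen on the future C3' to C1' sets C1' and C6 together, and the trans relation to the hydroxyl follows from the trans diol. It was turned down on step economy and predictability:
- The carboxyl carbon of A6 becomes C5, which the target needs as CH2, so reduction, activation and one-carbon extension (about four steps) are needed to reach aldehyde 8.
- A5 itself needs about four steps from 1.
- The chair/boat preference of cyclohexenyl silyl ketene acetals depends on the substrate.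

Key step: step 2

Assumption: the sense of induction of the two chiral catalysts (the cinchona amine in step 1, the ProPhenol ligand in step 5) is taken as written; both exist in pseudo-enantiomeric or antipodal forms, and the other form is used if the sense is the opposite.

## Route

Step 1
Reactants: 1 3-methylcyclohex-2-en-1-one
Product: 2 (1R,6R)-6-methyl-7-oxabicyclo[4.1.0]heptan-2-one
Conditions: 9-amino-9-deoxy-epi-quinidine (10 mol %), CF3CO2H (20 mol %), 50% aq. H2O2 (1.5 equiv), dioxane, 35 °C
Reagents that add atoms: hydrogen peroxide, OO
Why: Nucleophilic (Weitz–Scheffer type) epoxidation under iminium catalysis by a chiral primary amine salt, a reaction established for cyclic enones; hydroperoxide adds to C3 of the iminium ion on the face chosen by the catalyst and the enamine closes the oxirane, so both oxirane carbons are set together (cis by the ring).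

Step 2
Reactants: 2 (1R,6R)-6-methyl-7-oxabicyclo[4.1.0]heptan-2-one; 3 ethyl (2E)-but-2-enoate
Product: 5 ethyl (3R)-3-[(1R,3S,6R)-6-methyl-2-oxo-7-oxabicyclo[4.1.0]heptan-3-yl]butanoate, via lithium enolate 4 (not isolated)
Conditions: LiN(i-Pr)2 (1.05 equiv), THF, −78 °C; then 3 (1.2 equiv), −78 °C; AcOH, −78 °C
Reagents that add atoms: none
Why: Michael addition of a ketone lithium enolate to an (E)-enoate; the closest known reaction type is the kinetic conjugate addition of cyclohexanone lithium enolates to crotonates. The base can only remove a proton from C3 of 2, because an enolate towards C1 would put a double bond on an oxirane carbon, so the single enolate 4 forms. The oxirane is a temporary ring: it carries the future C4', and it removes the enone acceptor that in 1 itself would lead to a double Michael reaction. No ring is closed. The new ring stereocentre (C3 of the bicycle, later C1') is set by attack on the enolate face opposite to the oxirane oxygen, which is 1,3 to the reacting carbon and repels the incoming enoate, as in additions to cyclic vinyl oxiranes; this places the chain trans to the C–O bond that becomes the tertiary hydroxyl. The chain stereocentre (C3 of the butanoate, later C6) is set in a closed, lithium-bridged eight-membered transition state: the ring fixes the enolate as E(O), and the s-cis (E)-enoate binds lithium above the enolate oxygen with its β-methyl group turned away from the enolate C–O bond. This topicity gives the syn adduct, here 3S in the ring and 3R in the chain. The step needs 1,4- over 1,2-addition (secured by −78 °C and an ester acceptor) and kinetic control, so the adduct enolate is protonated at −78 °C before it can move a proton from C3 or open the oxirane.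

Step 3
Reactants: 5 ethyl (3R)-3-[(1R,3S,6R)-6-methyl-2-oxo-7-oxabicyclo[4.1.0]heptan-3-yl]butanoate
Product: 7 ethyl (3R)-3-[(1S,4R)-4-hydroxy-4-methylcyclohex-2-en-1-yl]butanoate, via epoxy hydrazone 6 (not isolated)
Conditions: N2H4·H2O (2.5 equiv), AcOH (0.2 equiv), EtOH, 0 to 20 °C
Reagents that add atoms: none
Why: Wharton transposition: hydrazone 6 opens the C1–O bond of the oxirane, loses N2 and gives the allylic alcohol with the double bond between the former carbonyl carbon and C1. The C6–O bond is not broken, so C4' keeps its configuration and the hydroxyl stands trans to the chain. The conversion of 6-alkyl-3-methyl-2,3-epoxycyclohexanones into 4-alkyl-1-methylcyclohex-2-en-1-ols is a known use of this reaction.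

Step 4
Reactants: 7 ethyl (3R)-3-[(1S,4R)-4-hydroxy-4-methylcyclohex-2-en-1-yl]butanoate
Product: 8 (3R)-3-[(1S,4R)-4-hydroxy-4-methylcyclohex-2-en-1-yl]butanal
Conditions: (i-Bu)2AlH (2.2 equiv), CH2Cl2, −78 °C; aq. potassium sodium tartrate
Reagents that add atoms: none
Why: Partial reduction of an ester by a dialkylaluminium hydride at low temperature; the first equivalent is taken up by the tertiary hydroxyl and the aluminium hemiacetal holds until work-up, so the aldehyde is not reduced further.

Step 5
Reactants: 8 (3R)-3-[(1S,4R)-4-hydroxy-4-methylcyclohex-2-en-1-yl]butanal; 9 methyl prop-2-ynoate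
Product: 11 methyl (4S,6R)-4-hydroxy-6-[(1S,4R)-4-hydroxy-4-methylcyclohex-2-en-1-yl]hept-2-ynoate, via alkynylzinc 10 (not isolated)
Conditions: (R,R)-ProPhenol (20 mol %), Ph3P=O (40 mol %), Me2Zn (4 equiv), 9 (3 equiv), toluene, 0 to 4 °C, slow addition of 8
Reagents that add atoms: none
Why: Catalytic enantioselective addition of a zinc alkynylide to an aldehyde under dinuclear zinc–ProPhenol catalysis, established for methyl propiolate. The catalyst delivers the alkynyl group to the Re face of 8 and so sets C4 as S, overriding the weak 1,3-induction from C6.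

Step 6
Reactants: 11 methyl (4S,6R)-4-hydroxy-6-[(1S,4R)-4-hydroxy-4-methylcyclohex-2-en-1-yl]hept-2-ynoate
Product: 13 methyl (2Z,4S,6R)-4-hydroxy-6-[(1S,4R)-4-hydroxy-4-methylcyclohex-2-en-1-yl]-2-iodohept-2-enoate, via vinylalanate 12 (not isolated)
Conditions: NaAlH2(OCH2CH2OCH3)2 (3 equiv), THF, −78 °C; then I2 (3 equiv), −78 to −20 °C; aq. Na2S2O3 and potassium sodium tartrate
Reagents that add atoms: iodine, II
Why: Alkoxide-directed trans-hydroalumination of a γ-hydroxy ynoate: hydride goes to C3 and aluminium to C2 within the five-membered oxa-aluminate 12, so aluminium is cis to C4. Iodinolysis with retention gives the Z-configured 2-iodo enoate; the low temperature spares the methyl ester.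

Step 7
Reactants: 13 methyl (2Z,4S,6R)-4-hydroxy-6-[(1S,4R)-4-hydroxy-4-methylcyclohex-2-en-1-yl]-2-iodohept-2-enoate; 14 5-bromo-2-methylpent-2-ene
Product: 16 methyl (2E,4S,6R)-4-hydroxy-6-[(1S,4R)-4-hydroxy-4-methylcyclohex-2-en-1-yl]-2-(4-methylpent-3-en-1-yl)hept-2-enoate, via alkylzinc bromide 15 (not isolated)
Conditions: Zn dust, LiCl, THF, 40 °C (14 to 15, 3.5 equiv); then 13, Pd(OAc)2 (3 mol %), SPhos (6 mol %), THF, 25 °C
Reagents that add atoms: none
Why: Negishi coupling of an alkenyl iodide with a primary alkylzinc halide, which keeps the double-bond geometry. The alkyl group takes the place of iodine cis to C4, which is the E enoate of the target (the descriptor changes only because the priorities change). The excess of 15 allows for the two free hydroxyls.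

Step 8
Reactants: 16 methyl (2E,4S,6R)-4-hydroxy-6-[(1S,4R)-4-hydroxy-4-methylcyclohex-2-en-1-yl]-2-(4-methylpent-3-en-1-yl)hept-2-enoate
Product: 17 methyl (2E,4S,6R)-4-(acetyloxy)-6-[(1S,4R)-4-hydroxy-4-methylcyclohex-2-en-1-yl]-2-(4-methylpent-3-en-1-yl)hept-2-enoate
Conditions: Ac2O (1.5 equiv), pyridine, 4-(dimethylamino)pyridine (5 mol %), CH2Cl2, 0 °C
Reagents that add atoms: acetic anhydride, CC(=O)OC(C)=O
Why: Acylation of a secondary alcohol in the presence of a tertiary one; the hindered C4' hydroxyl should not react at 0 °C with a small excess of anhydride. Placing this step last keeps the allylic acetate away from hydride and palladium.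

## Compound list

1 | 3-methylcyclohex-2-en-1-one | CC1=CC(=O)CCC1 | starting material
2 | (1R,6R)-6-methyl-7-oxabicyclo[4.1.0]heptan-2-one | C[C@@]12CCCC(=O)[C@@H]1O2 | intermediate
3 | ethyl (2E)-but-2-enoate | CCOC(=O)/C=C/C | starting material
4 | lithium (1S,6R)-6-methyl-7-oxabicyclo[4.1.0]hept-2-en-2-olate (C3 enolate of 2, same absolute configuration) | C[C@@]12CCC=C(O[Li])[C@@H]1O2 | intermediate (not isolated)
5 | ethyl (3R)-3-[(1R,3S,6R)-6-methyl-2-oxo-7-oxabicyclo[4.1.0]heptan-3-yl]butanoate | CCOC(=O)C[C@@H](C)[C@@H]1CC[C@@]2(C)O[C@H]2C1=O | intermediate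
6 | ethyl (3R)-3-[(1S,3S,6R)-2-hydrazinylidene-6-methyl-7-oxabicyclo[4.1.0]heptan-3-yl]butanoate (same configuration as 5) | CCOC(=O)C[C@@H](C)[C@@H]1CC[C@@]2(C)O[C@H]2C1=NN | intermediate (not isolated)
7 | ethyl (3R)-3-[(1S,4R)-4-hydroxy-4-methylcyclohex-2-en-1-yl]butanoate | CCOC(=O)C[C@@H](C)[C@H]1C=C[C@](C)(O)CC1 | intermediate
8 | (3R)-3-[(1S,4R)-4-hydroxy-4-methylcyclohex-2-en-1-yl]butanal | O=CC[C@@H](C)[C@H]1C=C[C@](C)(O)CC1 | intermediate
9 | methyl prop-2-ynoate | COC(=O)C#C | starting material
10 | methyl 3-(methylzincio)prop-2-ynoate | COC(=O)C#C[Zn]C | intermediate (not isolated)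
11 | methyl (4S,6R)-4-hydroxy-6-[(1S,4R)-4-hydroxy-4-methylcyclohex-2-en-1-yl]hept-2-ynoate | COC(=O)C#C[C@@H](O)C[C@@H](C)[C@H]1C=C[C@](C)(O)CC1 | intermediate
12 | sodium alkoxy(alkenyl)aluminate of 11: 2,2-bis(2-methoxyethoxy)-2,5-dihydro-1,2-oxaluminol-2-uide ring built from O4, Al and C2=C3, with Al on C2 cis to C4 and H on C3 (tertiary hydroxyl drawn free) | COC(=O)C1=C[C@H](C[C@@H](C)[C@H]2C=C[C@](C)(O)CC2)O[Al-]1(OCCOC)OCCOC.[Na+] | intermediate (not isolated)
13 | methyl (2Z,4S,6R)-4-hydroxy-6-[(1S,4R)-4-hydroxy-4-methylcyclohex-2-en-1-yl]-2-iodohept-2-enoate | COC(=O)/C(I)=C/[C@@H](O)C[C@@H](C)[C@H]1C=C[C@](C)(O)CC1 | intermediate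
14 | 5-bromo-2-methylpent-2-ene | CC(C)=CCCBr | starting material
15 | bromo(4-methylpent-3-en-1-yl)zinc | CC(C)=CCC[Zn]Br | intermediate (not isolated)
16 | methyl (2E,4S,6R)-4-hydroxy-6-[(1S,4R)-4-hydroxy-4-methylcyclohex-2-en-1-yl]-2-(4-methylpent-3-en-1-yl)hept-2-enoate | COC(=O)/C(=C/[C@@H](O)C[C@@H](C)[C@H]1C=C[C@](C)(O)CC1)CCC=C(C)C | intermediate
17 | methyl (2E,4S,6R)-4-(acetyloxy)-6-[(1S,4R)-4-hydroxy-4-methylcyclohex-2-en-1-yl]-2-(4-methylpent-3-en-1-yl)hept-2-enoate | COC(=O)/C(=C/[C@H](C[C@@H](C)[C@H]1C=C[C@](C)(O)CC1)OC(C)=O)CCC=C(C)C | target

## Step count and least certain steps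

Total steps: 8. Longest linear sequence: 8 steps (1 to 17); 3, 9 and 14 are bought.

**Step 2 (key step).** The most likely failure is poor facial discrimination at the enolate: if lithium bridges the enolate oxygen and the oxirane oxygen, the enoate can be steered to the face syn to the oxirane, which would give the C1' epimer. Further risks are loss of kinetic control by proton transfer between the adduct enolate and the ketone, and opening of the oxirane by the adduct enolate if the mixture warms.

The fallback forms the same bond by a Claisen rearrangement, where delivery is intramolecular and the trans relation is fixed by an oxirane opening. It sets out from 2 and comes back at 8.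
- Reduction of 2 (NaBH4, CeCl3, MeOH) gives the epoxy alcohol (1S,6R)-6-methyl-7-oxabicyclo[4.1.0]heptan-2-ol F1.
- Dehydration with Martin sulfurane, Ph2S[OC(CF3)2Ph]2, can only run towards the CH2 group and gives the vinyl oxirane (1S,6R)-6-methyl-7-oxabicyclo[4.1.0]hept-2-ene F2.
- Sodium allyloxide in allyl alcohol opens F2 at the allylic carbon with inversion to the trans hydroxy ether (1R,2R)-1-methyl-2-(prop-2-en-1-yloxy)cyclohex-3-en-1-ol F3.
- KOt-Bu in DMSO isomerises the allyl group to the cis enol ether (1R,2R)-1-methyl-2-[(1Z)-prop-1-en-1-yloxy]cyclohex-3-en-1-ol F4.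
- Heating in xylene at 140 °C should bring about the Claisen rearrangement through a chair. This places the new bond on the face of the old C–O bond (trans to the hydroxyl) and, from the Z enol ether, gives (2S)-2-[(1R,4R)-4-hydroxy-4-methylcyclohex-2-en-1-yl]propanal F5, which has the configuration of C1' and C6.
- Wittig reaction with Ph3P=CHOCH3 gives the enol ether (1R,4R)-4-[(2S)-4-methoxybut-3-en-2-yl]-1-methylcyclohex-2-en-1-ol F6.
- Near-neutral hydrolysis (Hg(OAc)2, aqueous THF, then KI) gives 8.

**Step 1.** Iminium formation with a β,β-disubstituted enone is slow, so conversion may be low and the background, unselective epoxidation may lower the enantiomeric purity.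

The fallback takes the configuration from a carbinol instead. It sets out from 1 and comes back at 2.
- Corey–Bakshi–Shibata reduction of 1 (antipode of the oxazaborolidine chosen for the S alcohol) gives (1S)-3-methylcyclohex-2-en-1-ol F7.
- Hydroxyl-directed epoxidation (VO(acac)2, t-BuOOH) on the face of the hydroxyl gives (1S,2S,6R)-6-methyl-7-oxabicyclo[4.1.0]heptan-2-ol F8.
- Oxidation with Dess–Martin periodinane gives 2.

**Step 3.** Epimerisation at C3 of the bicycle (the future C1') through hydrazone/ene-hydrazine tautomerism is possible, and so is the loss of material that is common in Wharton reactions when the diazene intermediate decomposes along other paths.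

The fallback replaces the hydrazone by a radical fragmentation. It sets out from 5 and comes back at 7.
- Reduction (NaBH4, CeCl3, MeOH, −40 °C) gives ethyl (3R)-3-[(1S,3S,6R)-2-hydroxy-6-methyl-7-oxabicyclo[4.1.0]heptan-3-yl]butanoate F9.
- Acylation with 1,1'-thiocarbonyldiimidazole gives ethyl (3R)-3-[(1S,3S,6R)-2-(1H-imidazole-1-carbothioyloxy)-6-methyl-7-oxabicyclo[4.1.0]heptan-3-yl]butanoate F10.
- Bu3SnH with azobisisobutyronitrile in benzene at 80 °C generates the carbinyl radical, which opens the oxirane; reduction of the resulting alkoxyl radical gives 7 with C1' untouched.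

**Step 5.** Aldol self-condensation of the enolisable aldehyde under the basic zinc conditions and incomplete catalyst control at C4 are the main risks.

The fallback sets C4 by reduction instead of addition. It sets out from 8 and comes back at 11.
- Addition of lithiated 9 (LiN(SiMe3)2, THF, −78 °C) gives 11 together with its C4 epimer methyl (4R,6R)-4-hydroxy-6-[(1S,4R)-4-hydroxy-4-methylcyclohex-2-en-1-yl]hept-2-ynoate F11.
- Oxidation of the mixture with Dess–Martin periodinane gives the ynone methyl (6R)-6-[(1S,4R)-4-hydroxy-4-methylcyclohex-2-en-1-yl]-4-oxohept-2-ynoate F12.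
- Corey–Bakshi–Shibata reduction with catecholborane (antipode chosen for 4S) gives 11.

## Further compounds

F1 | step 2 | (1S,6R)-6-methyl-7-oxabicyclo[4.1.0]heptan-2-ol (mixture of C2 epimers) | C[C@@]12CCCC(O)[C@@H]1O2
F2 | step 2 | (1S,6R)-6-methyl-7-oxabicyclo[4.1.0]hept-2-ene | C[C@@]12CCC=C[C@@H]1O2
F3 | step 2 | (1R,2R)-1-methyl-2-(prop-2-en-1-yloxy)cyclohex-3-en-1-ol | C=CCO[C@@H]1C=CCC[C@@]1(C)O
F4 | step 2 | (1R,2R)-1-methyl-2-[(1Z)-prop-1-en-1-yloxy]cyclohex-3-en-1-ol | C/C=C\O[C@@H]1C=CCC[C@@]1(C)O
F5 | step 2 | (2S)-2-[(1R,4R)-4-hydroxy-4-methylcyclohex-2-en-1-yl]propanal | O=C[C@@H](C)[C@H]1C=C[C@](C)(O)CC1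
F6 | step 2 | (1R,4R)-4-[(2S)-4-methoxybut-3-en-2-yl]-1-methylcyclohex-2-en-1-ol (E/Z mixture) | COC=C[C@@H](C)[C@H]1C=C[C@](C)(O)CC1
F7 | step 1 | (1S)-3-methylcyclohex-2-en-1-ol | CC1=C[C@@H](O)CCC1
F8 | step 1 | (1S,2S,6R)-6-methyl-7-oxabicyclo[4.1.0]heptan-2-ol | C[C@@]12CCC[C@H](O)[C@@H]1O2
F9 | step 3 | ethyl (3R)-3-[(1S,3S,6R)-2-hydroxy-6-methyl-7-oxabicyclo[4.1.0]heptan-3-yl]butanoate (mixture of C2 epimers) | CCOC(=O)C[C@@H](C)[C@@H]1CC[C@@]2(C)O[C@H]2C1O
F10 | step 3 | ethyl (3R)-3-[(1S,3S,6R)-2-(1H-imidazole-1-carbothioyloxy)-6-methyl-7-oxabicyclo[4.1.0]heptan-3-yl]butanoate | CCOC(=O)C[C@@H](C)[C@@H]1CC[C@@]2(C)O[C@H]2C1OC(=S)n1ccnc1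
F11 | step 5 | methyl (4R,6R)-4-hydroxy-6-[(1S,4R)-4-hydroxy-4-methylcyclohex-2-en-1-yl]hept-2-ynoate | COC(=O)C#C[C@H](O)C[C@@H](C)[C@H]1C=C[C@](C)(O)CC1
F12 | step 5 | methyl (6R)-6-[(1S,4R)-4-hydroxy-4-methylcyclohex-2-en-1-yl]-4-oxohept-2-ynoate | COC(=O)C#CC(=O)C[C@@H](C)[C@H]1C=C[C@](C)(O)CC1
A1 | alternative 1 | (1R,4R)-1-methyl-4-(prop-1-en-2-yl)cyclohex-2-en-1-ol | CC(=C)[C@H]1C=C[C@](C)(O)CC1
A2 | alternative 1 | (2S)-2-[(1R,4R)-4-hydroxy-4-methylcyclohex-2-en-1-yl]propan-1-ol | OC[C@@H](C)[C@H]1C=C[C@](C)(O)CC1
A3 | alternative 2 | (1S,6R)-6-methyl-7-oxabicyclo[4.1.0]hept-2-ene | C[C@@]12CCC=C[C@@H]1O2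
A4 | alternative 2 | (1R,4R)-4-[(2Z)-4-hydroxybut-2-en-2-yl]-1-methylcyclohex-2-en-1-ol | OC/C=C(/C)[C@H]1C=C[C@](C)(O)CC1
A5 | alternative 3 | (1R,6R)-6-hydroxy-6-methylcyclohex-2-en-1-yl propanoate | CCC(=O)O[C@@H]1C=CCC[C@@]1(C)O
A6 | alternative 3 | (2S)-2-[(1R,4R)-4-hydroxy-4-methylcyclohex-2-en-1-yl]propanoic acid | OC(=O)[C@@H](C)[C@H]1C=C[C@](C)(O)CC1
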